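**Plan** (atoms numbered as in the ent-kaurane skeleton)
- Cuts, in retrosynthetic order: ring D at C13–C16 and C15–C16; ring C at C9–C11 and C8–C14 (butadiene) and at C8–C15; the 7,20-lactone back to a temporary 19,20-lactone; ring A at C1–C10; then C5–C10 and C5=C6.
- Enabling feature: C19–C4–C5–C10–C20 is a five-carbon chain whose ends sit cis-1,3-diaxial on ring A. Written as a β-keto-δ-lactone (C5 ketone, C20 carbonyl, C19–O–C20 ring), it makes C10 doubly activated, and the C1–C3 arm on C4 can reach C10 only in bridged fashion.
- Forward order: geraniol gives the C4 quaternary aldehyde; dimethyl glutarate brings C20, C10, C9, C8 and C7; the temporary lactone is closed; ring A is closed by aldol; the helpers are removed (C5=O to CH2OH, lactone moved to C7); ring C by Diels–Alder; ring D by radical enyne cyclisation.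
- Stereochemistry: C4 from Sharpless epoxidation and a stereospecific 1,2-shift; C10 relayed from C4 through the bridge; C1 thermodynamic (equatorial); C5 by hydroboration anti to axial C19/C20; C8 and C9 by the ring A-controlled face of the cycloaddition; C13 by bridge geometry.

Key step: step 8

Remark: the C5/C10 epimers in 6–10 and the C15 epimers in 27–29 are carried as mixtures, because these centres are later oxidised or enolised.

**Step 1**
Reactants: 1 geraniol
Product: 2 (2S,3S)-2,3-epoxygeraniol
Conditions: Ti(OiPr)4 (5 mol %), L-(+)-diethyl tartrate (7 mol %), tBuOOH, 4 Å MS, CH2Cl2, −20 °C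
Reagents that add atoms: tert-butyl hydroperoxide CC(C)(C)OO
Why: Sharpless asymmetric epoxidation of the allylic alcohol, in which the L-(+)-tartrate–titanium complex should deliver oxygen to one face of the 2,3-alkene to give the (2S,3S)-epoxide that later fixes C4.

**Step 2**
Reactants: 2 (2S,3S)-2,3-epoxygeraniol
Product: 3 (2S,3S)-2,3-epoxygeranyl tert-butyldimethylsilyl ether
Conditions: TBSCl, imidazole, DMF, 0 °C → rt
Reagents that add atoms: tert-butyldimethylsilyl chloride CC(C)(C)[Si](C)(C)Cl
Why: Silyl ether formation at the primary alcohol provides the epoxy silyl ether needed for the rearrangement and touches no stereocentre.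

**Step 3**
Reactants: 3 (2S,3S)-2,3-epoxygeranyl tert-butyldimethylsilyl ether
Product: 4 (S)-3-(tert-butyldimethylsilyloxy)-2-methyl-2-(4-methylpent-3-enyl)propanal
Conditions: methylaluminium bis(4-bromo-2,6-di-tert-butylphenoxide) (2 equiv, made beforehand from AlMe3 and the phenol), CH2Cl2, −78 °C; aq. HCl work-up
Reagents that add atoms: none
Why: Lewis acid-promoted rearrangement of an epoxy silyl ether (semipinacol type), in which the tertiary C–O bond ionises and the siloxymethyl group migrates anti to it, so the epoxide chirality should be transferred stereospecifically to the all-carbon quaternary centre (future C4) while the former C2 becomes the aldehyde (future C5).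

**Step 4**
Reactants: 4 (S)-3-(tert-butyldimethylsilyloxy)-2-methyl-2-(4-methylpent-3-enyl)propanal; 5 dimethyl glutarate
Product: 6 dimethyl 2-[(2S)-2-(tert-butyldimethylsilyloxymethyl)-1-hydroxy-2,6-dimethylhept-5-enyl]pentanedioate (epimer mixture at the carbinol and at C10)
Conditions: LiN(iPr)2 (1.2 equiv), 5 (1.3 equiv), THF, −78 °C; then 4, −78 °C; AcOH quench at −78 °C
Reagents that add atoms: none
Why: Aldol addition of the lithium mono-enolate of the diester to the non-enolisable neopentyl aldehyde forms the C5–C10 bond, and the two new centres need no control because both are erased later by oxidation and enolisation.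

**Step 5**
Reactants: 6 aldol adduct
Product: 7 dimethyl 2-[(2S)-2-(tert-butyldimethylsilyloxymethyl)-2,6-dimethylhept-5-enoyl]pentanedioate
Conditions: Dess–Martin periodinane, NaHCO3, CH2Cl2, rt
Reagents that add atoms: none
Why: Dess–Martin oxidation of the hindered secondary alcohol should give the β-keto ester under neutral conditions that leave the quaternary C4 and the silyl ether untouched.

**Step 6**
Reactants: 7 β-keto diester
Product: 9 methyl 3-[(5S)-5-methyl-5-(4-methylpent-3-enyl)-2,4-dioxooxan-3-yl]propanoate, via hydroxy keto diester 8 (not isolated)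
Conditions: HF·pyridine, THF, 0 °C → rt; then PPTS (cat.), PhMe, 80 °C
Reagents that add atoms: none
Why: Fluoride desilylation frees the C19 hydroxyl, which lactonises onto the neighbouring C20 methyl ester (six-membered ring, whereas the C7 ester would need an eight-membered one) to install the temporary C19–O–C20 ring, the acidic medium avoiding retro-aldol loss of formaldehyde from 8.

**Step 7**
Reactants: 9 β-keto-δ-lactone
Product: 10 methyl 3-[(5S)-5-methyl-2,4-dioxo-5-(3-oxopropyl)oxan-3-yl]propanoate
Conditions: O3, CH2Cl2/MeOH, −78 °C (indicator end point); then Me2S, −78 °C → rt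
Reagents that add atoms: ozone [O-][O+]=O
Why: Ozonolysis with reductive work-up should cleave the electron-rich trisubstituted alkene faster than the keto tautomer of the β-keto lactone reacts, unveiling the C1 aldehyde on the three-carbon arm of C4.

**Step 8**
Reactants: 10 aldehyde β-keto-δ-lactone
Product: 12 methyl 3-[8-(tert-butyldimethylsilyloxy)-5-methyl-2,9-dioxo-3-oxabicyclo[3.3.1]nonan-1-yl]propanoate (C1–O equatorial on ring A and cis to C20), via bridged aldol 11 (not isolated)
Conditions: DBU (0.2 equiv), CH2Cl2, 0 °C → rt; then 2,6-lutidine, TBSOTf, −40 → 0 °C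
Reagents that add atoms: tert-butyldimethylsilyl triflate CC(C)(C)[Si](C)(C)OS(=O)(=O)C(F)(F)F
Why: The amine base removes the acidic C10–H of the β-keto-δ-lactone and the stabilised enolate adds to the C1 aldehyde held on the C4 arm, after which the aldolate is silylated in the same flask so that the reversible aldol is drained toward product. The closest known reaction type is the intramolecular aldol closure of 2-(3-oxopropyl)-1,3-dicarbonyl compounds to 2-hydroxybicyclo[3.3.1]nonan-9-ones (bridged Robinson-type annulation). Ring A closes in a 6-(enolendo)-exo-trig mode on the carbonyl carbon C1, giving a 3-oxabicyclo[3.3.1]nonane in which ring A and the lactone are both chairs. C10 is controlled by C4 through the lactone tether, because the arm can reach only the enolate face on its own side, which makes C20 and C19 cis-diaxial and places the C9 chain equatorial; C1 is expected to settle under thermodynamic control with the oxygen equatorial and hydrogen-bonded to the lactone carbonyl before trapping. The step needs regioselective enolisation (only C10 carries an α-hydrogen, C4 being quaternary), chemoselectivity for the aldehyde (its own enolate could only close a four-membered ring) and no dehydration (C10 becomes quaternary and bridgehead).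

**Step 9**
Reactants: 12 silylated bridged aldol
Product: 13 methyl 3-[8-(tert-butyldimethylsilyloxy)-5-methyl-9-methylidene-2-oxo-3-oxabicyclo[3.3.1]nonan-1-yl]propanoate
Conditions: Zn, CH2Br2, TiCl4 (reagent formed beforehand in THF), CH2Cl2, 0 °C → rt
Reagents that add atoms: dibromomethane BrCBr
Why: Takai–Lombardo methylenation, a non-basic reagent selective for ketones over lactones and esters, should convert the C5 carbonyl flanked by quaternary C4 and C10 into the exocyclic C5=C6 methylene without retro-Claisen cleavage.

**Step 10**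
Reactants: 13 methylene bridged lactone ester
Product: 16 spirolactone alcohol 7-(tert-butyldimethylsilyloxy)-10-(hydroxymethyl)-10-methyl-11-methylidene-2-oxaspiro[5.5]undecan-3-one (ring A: 1-OTBS; 4-Me; 4-CH2OH; 5-methylidene; C10 spiro to the 7,20-lactone), via lithium carboxylate 14 (not isolated), via dihydroxy acid 15 (not isolated)
Conditions: LiOH·H2O (1.1 equiv), THF/H2O, 0 °C; solvent exchange; LiBH4, THF, 0 → 45 °C; then 1 M HCl, rt
Reagents that add atoms: lithium hydroxide [Li+].[OH-]
Why: Chemoselective saponification of the unhindered methyl ester, LiBH4 reduction of the bridged lactone beside the inert lithium carboxylate, and acid-induced δ-lactonisation of the C20 hydroxyl onto C7 transpose the lactone to the 7,20-position and free C19–OH, while the C1 oxygen stays silylated so that no 1,7-lactone can form.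

**Step 11**
Reactants: 16 spirolactone alcohol
Product: 17 diacetate (ring A: 1-OAc; 4-Me; 4-CH2OAc; 5-methylidene; C10 spiro to the 7,20-lactone)
Conditions: Ac2O, Cu(OTf)2 (5 mol %), CH2Cl2, 0 °C → rt
Reagents that add atoms: acetic anhydride CC(=O)OC(C)=O
Why: Lewis acid-catalysed acetylation esterifies the C19 alcohol and exchanges the C1 silyl ether directly for the acetate (silyl ether to acetate conversion), so that a free C1 hydroxyl next to the lactone never builds up.

**Step 12**
Reactants: 17 diacetate
Product: 18 primary alcohol (ring A: 1-OAc; 4-Me; 4-CH2OAc; 5-H with equatorial CH2OH; C10 spiro to the 7,20-lactone)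
Conditions: BH3·SMe2 (1.1 equiv), THF, 0 °C; then 30% H2O2, aq. NaHCO3, 0 °C → rt
Reagents that add atoms: hydrogen peroxide OO
Why: Hydroboration–oxidation of the 1,1-disubstituted alkene, in which borane should approach C5=C6 from the ring face opposite to the axial C19 and C20 substituents and deliver H axially to C5 (C6 equatorial), the alkene reacting far faster than the lactone or acetates at 0 °C.

**Step 13**
Reactants: 18 primary alcohol
Product: 19 silyl ether (as 18 with C6–OSi(tBu)Ph2)
Conditions: TBDPSCl, imidazole, DMF, rt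
Reagents that add atoms: tert-butyldiphenylsilyl chloride CC(C)(C)[Si](Cl)(c1ccccc1)c1ccccc1
Why: Silyl ether formation protects the primary C6 alcohol to the end and enlarges the C5 flank of the lactone for the later cycloaddition.

**Step 14**
Reactants: 19 silyl ether
Product: 21 α-hydroxymethylidene lactone (enol of the C8-formyl lactone; C15 installed), via enaminone 20 (not isolated)
Conditions: tBuOCH(NMe2)2 (3 equiv), PhMe, 80 °C; then 1 M HCl, THF, 0 °C
Reagents that add atoms: tert-butoxybis(dimethylamino)methane CN(C)C(OC(C)(C)C)N(C)C; water O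
Why: Aminomethylenation of the only lactone α-methylene (C8) with the formamide acetal under neutral conditions that leave the less acidic acetates alone, followed by acid hydrolysis of the enaminone, should introduce C15 as the formyl enol.

**Step 15**
Reactants: 21 α-hydroxymethylidene lactone
Product: 23 4-formyl-5,6-dihydropyran-2-one dienophile (C8=C9; C8–CHO; ring A as in 19), via selenide 22 (not isolated)
Conditions: PhSeCl, pyridine, CH2Cl2, 0 °C; then 30% H2O2, 0 °C → rt
Reagents that add atoms: none
Why: α-Selenenylation of the 1,3-dicarbonyl enol and selenoxide syn-elimination toward C9, the only carbon with β-hydrogens, should give the doubly activated C8=C9 alkene.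

**Step 16**
Reactants: 23 formyl enoate dienophile; 24 buta-1,3-diene
Product: 25 Diels–Alder adduct (ring C as a C12=C13 cyclohexene cis-fused to the lactone at C8–C9; C8 bearing CHO; ring A as in 19)
Conditions: 24 (excess), ZnCl2 (1 equiv), CH2Cl2, −20 °C → rt, sealed tube
Reagents that add atoms: none
Why: Lewis acid-promoted Diels–Alder reaction of the chelated 2-formyl enoate forms C9–C11 and C8–C14 suprafacially, and the diene should add to the lactone face flanked by the small C1 acetoxy group and away from the C5 CH2OSi substituent, which sets C8 and C9.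

**Step 17**
Reactants: 25 Diels–Alder adduct; 26 ethynylmagnesium bromide
Product: 27 propargylic alcohol (C8–CH(OH)–C≡CH; C15 epimers)
Conditions: 26 (1.5 equiv), THF, −78 → −30 °C; AcOH quench
Reagents that add atoms: none
Why: Grignard 1,2-addition of the alkynyl reagent to the neopentyl aldehyde at low temperature, where acetates and lactone react far more slowly, installs C16–C17, and the C15 configuration is irrelevant because it is oxidised in step 19.

**Step 18**
Reactants: 27 propargylic alcohol
Product: 29 allylic alcohol with the bicyclo[3.2.1]octane (15-hydroxy; 16-methylidene; 6-O-silyl), via vinylstannane 28 (not isolated)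
Conditions: Bu3SnH, AIBN (cat.), PhH, 80 °C; then PPTS, wet CH2Cl2, rt
Reagents that add atoms: none
Why: Radical enyne cyclisation, in which the stannyl radical adds to the terminal alkyne and the vinyl radical closes 5-exo-trig onto C13 of the ring C alkene, forms ring D with the C13 configuration forced by the bridge, and protodestannylation then leaves the exocyclic methylene.

**Step 19**
Reactants: 29 allylic alcohol
Product: 30 6-O-(tert-butyldiphenylsilyl) ether of the target
Conditions: Dess–Martin periodinane, NaHCO3, CH2Cl2, 0 °C → rt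
Reagents that add atoms: none
Why: Dess–Martin oxidation of the allylic alcohol should give the α-methylene cyclopentanone under neutral conditions.

**Step 20**
Reactants: 30 silyl ether of the target
Product: 31 target CNP0105570.2
Conditions: HF·pyridine, pyridine/THF, 0 °C → rt
Reagents that add atoms: none
Why: Fluoride cleavage of the silyl ether with buffered HF·pyridine should release the C6 alcohol without touching the acetates, the lactone or the exo-methylene ketone.

**Compound list**
1 | geraniol | CC(C)=CCC/C(C)=C/CO | starting material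
2 | (2S,3S)-2,3-epoxygeraniol | CC(C)=CCC[C@]1(C)O[C@H]1CO | intermediate
3 | (2S,3S)-2,3-epoxygeranyl tert-butyldimethylsilyl ether | CC(C)=CCC[C@]1(C)O[C@H]1CO[Si](C)(C)C(C)(C)C | intermediate
4 | (S)-3-(tert-butyldimethylsilyloxy)-2-methyl-2-(4-methylpent-3-enyl)propanal | CC(C)=CCC[C@@](C)(CO[Si](C)(C)C(C)(C)C)C=O | intermediate
5 | dimethyl glutarate | COC(=O)CCCC(=O)OC | starting material
6 | dimethyl 2-[(2S)-2-(tert-butyldimethylsilyloxymethyl)-1-hydroxy-2,6-dimethylhept-5-enyl]pentanedioate (epimer mixture) | CC(C)=CCC[C@@](C)(CO[Si](C)(C)C(C)(C)C)C(O)C(CCC(=O)OC)C(=O)OC | intermediate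
7 | dimethyl 2-[(2S)-2-(tert-butyldimethylsilyloxymethyl)-2,6-dimethylhept-5-enoyl]pentanedioate | CC(C)=CCC[C@@](C)(CO[Si](C)(C)C(C)(C)C)C(=O)C(CCC(=O)OC)C(=O)OC | intermediate
8 | dimethyl 2-[(2S)-2-(hydroxymethyl)-2,6-dimethylhept-5-enoyl]pentanedioate | CC(C)=CCC[C@@](C)(CO)C(=O)C(CCC(=O)OC)C(=O)OC | intermediate
9 | methyl 3-[(5S)-5-methyl-5-(4-methylpent-3-enyl)-2,4-dioxooxan-3-yl]propanoate | CC(C)=CCC[C@@]1(C)COC(=O)C(CCC(=O)OC)C1=O | intermediate
10 | methyl 3-[(5S)-5-methyl-2,4-dioxo-5-(3-oxopropyl)oxan-3-yl]propanoate | O=CCC[C@@]1(C)COC(=O)C(CCC(=O)OC)C1=O | intermediate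
11 | methyl 3-(8-hydroxy-5-methyl-2,9-dioxo-3-oxabicyclo[3.3.1]nonan-1-yl)propanoate; C1–OH equatorial on ring A; C19–O–C20 bridge diaxial | COC(=O)CC[C@]1(C(=O)OC2)[C@@H](O)CC[C@]2(C)C1=O | intermediate
12 | tert-butyldimethylsilyl ether of 11 | COC(=O)CC[C@]1(C(=O)OC2)[C@@H](O[Si](C)(C)C(C)(C)C)CC[C@]2(C)C1=O | intermediate
13 | 9-methylidene analogue of 12 (C5=C6) | COC(=O)CC[C@]1(C(=O)OC2)[C@@H](O[Si](C)(C)C(C)(C)C)CC[C@]2(C)C1=C | intermediate
14 | lithium carboxylate of 13 | [Li+].[O-]C(=O)CC[C@]1(C(=O)OC2)[C@@H](O[Si](C)(C)C(C)(C)C)CC[C@]2(C)C1=C | intermediate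
15 | 19,20-dihydroxy C7 acid (ring A: 1-OTBS; 5-methylidene) | OC(=O)CC[C@]1(CO)[C@@H](O[Si](C)(C)C(C)(C)C)CC[C@@](C)(CO)C1=C | intermediate
16 | 7-(tert-butyldimethylsilyloxy)-10-(hydroxymethyl)-10-methyl-11-methylidene-2-oxaspiro[5.5]undecan-3-one (7,20-lactone; 19-OH; 1-OTBS) | O=C1CC[C@]2(CO1)[C@@H](O[Si](C)(C)C(C)(C)C)CC[C@@](C)(CO)C2=C | intermediate
17 | 1,19-diacetate (7,20-lactone; 5-methylidene) | O=C1CC[C@]2(CO1)[C@@H](OC(C)=O)CC[C@@](C)(COC(C)=O)C2=C | intermediate
18 | 1,19-diacetate 6-alcohol (C5–H axial; CH2OH equatorial) | O=C1CC[C@]2(CO1)[C@@H](OC(C)=O)CC[C@@](C)(COC(C)=O)[C@H]2CO | intermediate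
19 | 6-O-(tert-butyldiphenylsilyl) ether of 18 | O=C1CC[C@]2(CO1)[C@@H](OC(C)=O)CC[C@@](C)(COC(C)=O)[C@H]2CO[Si](c1ccccc1)(c1ccccc1)C(C)(C)C | intermediate
20 | C8-(dimethylaminomethylidene) lactone | CN(C)C=C1C[C@]2(COC1=O)[C@@H](OC(C)=O)CC[C@@](C)(COC(C)=O)[C@H]2CO[Si](c1ccccc1)(c1ccccc1)C(C)(C)C | intermediate
21 | C8-(hydroxymethylidene) lactone (formyl enol) | OC=C1C[C@]2(COC1=O)[C@@H](OC(C)=O)CC[C@@](C)(COC(C)=O)[C@H]2CO[Si](c1ccccc1)(c1ccccc1)C(C)(C)C | intermediate
22 | C8-formyl C8-phenylselanyl lactone | O=CC1([Se]c3ccccc3)C[C@]2(COC1=O)[C@@H](OC(C)=O)CC[C@@](C)(COC(C)=O)[C@H]2CO[Si](c1ccccc1)(c1ccccc1)C(C)(C)C | intermediate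
23 | C8-formyl C8=C9 unsaturated lactone | O=CC1=C[C@]2(COC1=O)[C@@H](OC(C)=O)CC[C@@](C)(COC(C)=O)[C@H]2CO[Si](c1ccccc1)(c1ccccc1)C(C)(C)C | intermediate
24 | buta-1,3-diene | C=CC=C | starting material
25 | Diels–Alder adduct (C12=C13; C8–CHO; rings C and lactone cis-fused) | O=C[C@]12CC=CC[C@H]1[C@]1(COC2=O)[C@@H](OC(C)=O)CC[C@@](C)(COC(C)=O)[C@H]1CO[Si](c1ccccc1)(c1ccccc1)C(C)(C)C | intermediate
26 | ethynylmagnesium bromide | C#C[Mg]Br | starting material
27 | propargylic alcohol (C15 epimers) | C#CC(O)[C@]12CC=CC[C@H]1[C@]1(COC2=O)[C@@H](OC(C)=O)CC[C@@](C)(COC(C)=O)[C@H]1CO[Si](c1ccccc1)(c1ccccc1)C(C)(C)C | intermediate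
28 | C17-tributylstannyl bicyclo[3.2.1]octane allylic alcohol | CCCC[Sn](CCCC)(CCCC)C=C1C(O)[C@]23C[C@H]1CC[C@H]2[C@]1(COC3=O)[C@@H](OC(C)=O)CC[C@@](C)(COC(C)=O)[C@H]1CO[Si](c1ccccc1)(c1ccccc1)C(C)(C)C | intermediate
29 | 15-hydroxy-16-methylidene compound (C15 epimers) | C=C1C(O)[C@]23C[C@H]1CC[C@H]2[C@]1(COC3=O)[C@@H](OC(C)=O)CC[C@@](C)(COC(C)=O)[C@H]1CO[Si](c1ccccc1)(c1ccccc1)C(C)(C)C | intermediate
30 | 6-O-(tert-butyldiphenylsilyl) ether of the target | C=C1C(=O)[C@]23C[C@H]1CC[C@H]2[C@]1(COC3=O)[C@@H](OC(C)=O)CC[C@@](C)(COC(C)=O)[C@H]1CO[Si](c1ccccc1)(c1ccccc1)C(C)(C)C | intermediate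
31 | CNP0105570.2 | C=C1C(=O)[C@]23C[C@H]1CC[C@H]2[C@]1(COC3=O)[C@@H](OC(C)=O)CC[C@@](C)(COC(C)=O)[C@H]1CO | target

Total step count: 20
Longest linear sequence: 20 steps (from geraniol)

**Steps most likely to fail**

Step 8. The reversible aldol may settle on the axial C1 carbinol or on a mixture, or revert before the silyl trap acts. The fallback sets the C1 stereocentre by hydride instead of by the aldol. It sets out from 10: the aldol is run without silylation, and the mixture of 11 and its axial C1 epimer F1 is oxidised with Dess–Martin periodinane to the C1 ketone F2. Reduction with NaBH4 (MeOH/CH2Cl2, −78 °C) should then attack the C1 carbonyl axially, while the C5 ketone between two quaternary carbons stays untouched. The equatorial alcohol 11 is silylated as in step 8, and the route is rejoined at 12.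

Step 9. Methylene transfer to the C5 carbonyl flanked by two quaternary carbons may not take place, or the Lewis-acidic reagent may open the β-keto lactone. The fallback is a Peterson olefination that sets out from 12. Me3SiCH2Li/CeCl3 in THF at −78 °C, an organocerium reagent that adds to ketones in preference to lactones and esters, should give the β-hydroxysilane F3. BF3·OEt2 in CH2Cl2 at 0 °C then eliminates trimethylsilanol, and the route is rejoined at 13.

Step 16. The cycloaddition at the neopentyl C9 may be sluggish, with competing oxadiene reactivity or oligomerisation of the formyl enoate and loss of facial selectivity at the temperatures then needed. The fallback sets out from 23 and uses the far more nucleophilic 2-(trimethylsilyloxy)buta-1,3-diene at low temperature. Its nucleophilic terminus bonds to C9, giving the silyl enol ether adduct F4 (C12–OSiMe3, C12=C13). CsF and PhNTf2 convert this regiospecifically into the enol triflate F5, and reduction with Pd(OAc)2, PPh3, HCO2H and Et3N in DMF removes the oxygen, so that the route is rejoined at 25.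

**Further compounds**
F1 | step 8 | axial C1 epimer of 11 | COC(=O)CC[C@]1(C(=O)OC2)[C@H](O)CC[C@]2(C)C1=O
F2 | step 8 | methyl 3-(5-methyl-2,8,9-trioxo-3-oxabicyclo[3.3.1]nonan-1-yl)propanoate (C1 ketone) | COC(=O)CC[C@]1(C(=O)OC2)C(=O)CC[C@]2(C)C1=O
F3 | step 9 | C5 β-hydroxysilane from 12 (9-hydroxy-9-(trimethylsilylmethyl)) | COC(=O)CC[C@]1(C(=O)OC2)[C@@H](O[Si](C)(C)C(C)(C)C)CC[C@]2(C)C1(O)C[Si](C)(C)C
F4 | step 16 | C12 trimethylsilyl enol ether analogue of 25 | O=C[C@]12CC=C(O[Si](C)(C)C)C[C@H]1[C@]1(COC2=O)[C@@H](OC(C)=O)CC[C@@](C)(COC(C)=O)[C@H]1CO[Si](c1ccccc1)(c1ccccc1)C(C)(C)C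
F5 | step 16 | C12 enol triflate analogue of 25 | O=C[C@]12CC=C(OS(=O)(=O)C(F)(F)F)C[C@H]1[C@]1(COC2=O)[C@@H](OC(C)=O)CC[C@@](C)(COC(C)=O)[C@H]1CO[Si](c1ccccc1)(c1ccccc1)C(C)(C)C
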